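## The problem

6-n-Heneicosyl-2,4-dimethoxyphenol (11) is an achiral benzene with four substituents in a 1,2,3,5 array: a free hydroxyl on C1, methyl ethers on C2 and C4, an unbranched C21 chain on C6, and hydrogens on C3 and C5. With no stereocentre in the target, the task is regiochemical: three oxygens in a 1,2,4 relationship must be told apart (one free, two methylated), and the chain must stand ortho to the free hydroxyl and meta to both methoxy groups. Electrophilic substitution on the chain-free dimethoxyphenol would favour C5, which is para to the C2 ether and ortho to the C4 ether, over C6, which only the hydroxyl activates; the ring is better built around its substituents. The free phenol has a para methoxy group and is therefore a hydroquinone monoether, easily oxidized to a quinone; it should be unmasked last and never meet the oxidant that creates the aromatic ring. The C21 chain is inert but makes every intermediate waxy and poorly soluble in cold polar solvents, which argues against cryogenic organometallic steps. Stereocentres that arise on the way neither can nor need control anything, since aromatization erases them. The enabling feature is the 1,3 relationship of the oxygens on C2 and C4 with C3 between them: written as carbonyls they make the ring a cyclohexane-1,3-dione in which C6 is β to the C4 carbonyl and C1 is α to the C2 carbonyl, so C1 can arrive as the central carbon of a malonate that already carries its oxygen as an ether, and C6 as the β-carbon of an enone.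

## Retrosynthesis

**11 to 10.** The oxygen–benzyl bond at C1 is cut, leading to 2-(benzyloxy)-1-heneicosyl-3,5-dimethoxybenzene (10). Benzyl is preferred to its neighbours because it is inert to the alkoxide, hydroxide, dilute acid and iodine the ring must pass through, is distinguishable from the two methyl ethers, and leaves under neutral, reducing conditions that suit an oxidation-prone phenol. A silyl ether would not survive the basic annulation, and a third methyl group could not be removed selectively. Compound 10 no longer contains the sensitive phenol. The forward step must cleave one ether out of three.

**10 to 9.** Both O–CH3 bonds are cut and the ring is lowered by one oxidation level, giving 4-(benzyloxy)-5-heneicosylcyclohexane-1,3-dione (9). The difference between the three oxygens is now encoded in the hybridization of their carbons: C2 and C4 are carbonyl carbons, C1 is an sp3 carbon bearing an ether. Only carbonyl groups can be captured as methyl enol ethers when the ring is oxidized in methanol. The neighbouring option, aromatizing first and methylating in a separate step, costs one step more and is held in reserve. The forward reaction must remove two hydrogens, install both methyl groups and leave the benzyl ether in place.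

**9 to 7.** An ester carbon is added to C1, giving ethyl 1-(benzyloxy)-2-heneicosyl-4,6-dioxocyclohexane-1-carboxylate (7); the β-keto acid 8 lies between. The ester is the second acidifying group that makes C1 a malonate carbon. Carrying it for one step and then removing it is simpler than generating a carbanion on a singly activated benzyloxyacetyl unit. The forward reaction is ester hydrolysis and decarboxylation without opening of the ring.

**7 to 4 and 5.** Two ring bonds are cut together, C1–C6 and C2–C3 (target numbering). C1 and C2 come from diethyl 2-(benzyloxy)malonate (5); C3 to C6 and the whole chain come from (E)-pentacos-3-en-2-one (4); the open-chain adduct 6 lies between. Cutting only C1–C6 of an aromatic precursor would leave a long polyketone with carbon, not oxygen, on C1. Cutting at C4–C5 or C5–C6 would need an alkoxy ketone fragment whose enolization is ambiguous. The chosen cut uses each fragment in its natural polarity: the malonate carbon is a nucleophile and its ester an acyl electrophile, while the enone β-carbon is an electrophile and its methyl group a nucleophile. It also places the C1 oxygen in a purchased reagent. The forward reaction must add a tertiary, alkoxy-substituted carbanion to a β-alkyl enone and then close a Claisen condensation that creates a quaternary carbon.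

**4 to 2 and 3.** The enone double bond is cut, giving docosanal (2) and the stabilized ylide 1-(triphenylphosphoranylidene)propan-2-one (3). A Wittig reaction is preferred to a crossed aldol condensation of 2 with a simple methyl ketone, which would suffer from self-condensation of the aldehyde and double condensation. The stabilized ylide gives the E geometry, although the annulation does not depend on it.

**2 to 1.** Only the oxidation level changes. 1-Docosanol (1) is a commodity fatty alcohol; its carbinol carbon becomes ring carbon C6, so 21 carbons remain as the chain. The forward step must stop at the aldehyde.

## Roads not taken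

**Alternative 1:** the cut is the C5–C6 ring bond of a precursor already at the resorcinol oxidation level.
- Key step: 3-(benzyloxy)-2-heneicosyl-6-methyl-4H-pyran-4-one A1 would be opened by hot aqueous-ethanolic KOH to an acyclic 1,3,5-triketone. Its terminal methyl carbanion condenses with the chain ketone and, after loss of water, gives 4-(benzyloxy)-5-heneicosylbenzene-1,3-diol A2 as the product of the key step. Double O-methylation and hydrogenolysis would finish.
- Merits: the arene arrives at the right oxidation level, so no oxidant is needed. The two hydroxyls of A2 are methylated by an ordinary Williamson reaction while C1 is already masked. In this respect the road is cleaner than the oxidative methanolysis of the chosen plan.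
- Weak point, supply: A1 must first be assembled from 5-hydroxy-2-methyl-4H-pyran-4-one A3 by hydroxyalkylation with heneicosanal A4 followed by deoxygenation of the carbinol and O-benzylation. The aldehyde A4 is an odd-chain compound, far less accessible than the even-chain alcohol 1.
- Weak point, selectivity: the opened triketone can close a six-membered ring in two ways. The methyl group can attack the chain ketone (wanted), or the chain α-methylene can attack the acetyl carbonyl. Hydroxide can also cleave the triketone by retro-Claisen reaction or let it close back to the pyranone.
- Comparison: the length is similar (about seven steps). Against the better redox economy of this road, the chosen plan sets two-step access to both annulation partners from commodity materials and a ring closure with only one possible six-membered mode.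

**Alternative 2:** the cut is the C4–C5 bond, formed by electrocyclization of a dienylketene.
- Key step: 3-methoxy-4-(methoxymethoxy)-4-(tricos-1-en-2-yl)cyclobut-2-en-1-one A5 would, on heating in toluene, open to the ketene and close to 3-heneicosyl-5-methoxy-4-(methoxymethoxy)phenol A6 after tautomerization. Methylation of the new phenol of A6 and acidic removal of the acetal would follow.
- Merits: every oxygen carries its own label from the start, the ring forms thermally without reagents at the aromatic oxidation level, and the substitution pattern is fixed by connectivity alone. In certainty of regiochemistry this road is better than the chosen one.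
- Weak points: 3-methoxycyclobut-3-ene-1,2-dione A7 must be made from a squarate diester by partial reduction, because the position that becomes C3–H has to be unsubstituted. 2-Bromotricos-1-ene A8 must be prepared and lithiated at low temperature, where C21 compounds dissolve poorly. The addition must select the ketone carbonyl of A7 over its vinylogous ester carbonyl, and a tertiary alcohol must be protected.
- Comparison: this comes to roughly eight or nine steps against six. The chosen plan offers fewer steps, no cryogenic organometallic chemistry on waxy substrates and cheap inputs, and accepts in exchange an aromatization of less certain selectivity.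

**Alternative 3:** the cut is the same C1–C6 bond as in the chosen plan, but in an acyclic tetraketide.
- Key step: methyl 3,5,7-trioxooctacosanoate A9 in dilute aqueous-methanolic KOH would undergo aldol addition of its C2 carbanion to the C7 ketone and aromatize to methyl 2-heneicosyl-4,6-dihydroxybenzoate A10 by dehydration and enolization. The ester carbon of A10 marks the phenol site and would be exchanged for oxygen by O-methylation, reduction to the aldehyde, Baeyer–Villiger (Dakin-type) oxidation and formate hydrolysis.
- Merits: the arene forms directly, both hydroxyls are free for clean methylation, and the endgame is reliable. The tetraketide A9 would come from methyl docosanoate A11 as acyl donor, as cheap as 1, and the polyanion of methyl 3,5-dioxohexanoate A12 as acceptor. In the reliability of its oxygen differentiation this road is better, and the fallback to the key step below borrows its endgame.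
- Weak points: polyanion chemistry in cold THF with a waxy ester; a tetraketide that can also close by Claisen condensation to an acylphloroglucinol or lactonize to a pyranone, depending delicately on the medium; and three to four steps spent trading a carbon on C1 for oxygen.
- Comparison: about eight steps. The chosen plan forms the same bond with the oxygen already on C1.

Key step: step 3

Assumption: diethyl 2-(benzyloxy)malonate (5) is taken as a purchasable malonate, and compounds 7 to 9 are drawn as diketo tautomers although they should exist largely as enols.

## Route

Step 1
Reactants: 1 1-docosanol
Product: 2 docosanal
Conditions: TEMPO (10 mol %), PhI(OAc)2 (1.1 equiv), CH2Cl2, 30 °C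
Reagents that add atoms: none
Why: Oxoammonium (TEMPO) oxidation of a primary alcohol with PhI(OAc)2 as terminal oxidant; without water it should stop at the aldehyde, and no other functional group is present.

Step 2
Reactants: 2 docosanal; 3 1-(triphenylphosphoranylidene)propan-2-one
Product: 4 (E)-pentacos-3-en-2-one
Conditions: toluene, 90 °C
Reagents that add atoms: none
Why: Wittig olefination with a stabilized acyl ylide, which reacts cleanly with unhindered aliphatic aldehydes and gives the E-alkene selectively; the long chain does not interfere.

Step 3
Reactants: 4 (E)-pentacos-3-en-2-one; 5 diethyl 2-(benzyloxy)malonate
Product: 7 ethyl 1-(benzyloxy)-2-heneicosyl-4,6-dioxocyclohexane-1-carboxylate (racemic), via Michael adduct 6 (not isolated)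
Conditions: NaOEt (1.2 equiv), EtOH–THF, rt to reflux; then 1 M HCl
Reagents that add atoms: none
Why: Tandem Michael–Claisen (Dieckmann-type) annulation, the reaction by which dialkyl malonates and alkenyl methyl ketones give cyclohexane-1,3-diones (the dimedone synthesis), applied here to a 2-alkoxymalonate. Ethoxide deprotonates 5 between its two esters and the soft, doubly stabilized carbanion adds to the β-carbon of 4 to give ketone 6, forming the future C1–C6 bond; 1,2-addition is reversible and leads nowhere. Proton transfer moves the enolate of 6 to the methyl terminus, which attacks one of the two geminal esters and expels ethoxide, forming the C2–C3 bond in a 6-(enolendo)-exo-trig closure allowed by Baldwin's rules. The only other enolate of 6, at the internal methylene, could reach an ester only through a four-membered ring, and the malonate carbon is fully substituted after the first step, so neither a second Michael addition nor a Knoevenagel condensation can compete. Both steps are reversible and the sequence is pulled forward by deprotonation of 7 at C3 to the delocalized 1,3-dione enolate, which also shields the ring carbonyls from retro-Claisen attack by ethoxide. Two stereocentres arise: the chain-bearing carbon is set in the Michael step with no controlling element and is racemic, and the quaternary carbon is set by which of the two diastereotopic esters is attacked, for which only a weak substrate bias can be expected. Neither needs control, since step 4 removes the ester and step 5 flattens both carbons. The benzyl ether is inert to ethoxide and cannot leave by β-elimination, because no carbanion can form on the adjacent chain-bearing carbon.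

Step 4
Reactants: 7 ethyl 1-(benzyloxy)-2-heneicosyl-4,6-dioxocyclohexane-1-carboxylate
Product: 9 trans-4-(benzyloxy)-5-heneicosylcyclohexane-1,3-dione (racemic), via keto acid 8 (not isolated)
Conditions: 2 M NaOH aq (3 equiv), EtOH, reflux; then 6 M HCl to pH 1, 70 °C
Reagents that add atoms: sodium hydroxide, [Na+].[OH-] (its oxygen is carried only by acid 8 and leaves again as CO2; 9 gains nothing but hydrogen)
Why: Saponification followed by acid-promoted decarboxylation of the β-keto acid 8 (ketonic cleavage of a β-keto ester); under hydroxide the ring is present as the dione enolate, which protects the C2 carbonyl against retro-Claisen opening, and the benzyl ether tolerates both media. The benzyloxy-bearing carbon of 9 is epimerizable and should settle trans to the chain, but its configuration is irrelevant.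

Step 5
Reactants: 9 trans-4-(benzyloxy)-5-heneicosylcyclohexane-1,3-dione
Product: 10 2-(benzyloxy)-1-heneicosyl-3,5-dimethoxybenzene
Conditions: I2 (2 equiv), MeOH, reflux; then aq Na2S2O3
Reagents that add atoms: methanol, CO
Why: Iodine–methanol oxidative aromatization of a cyclohexane-1,3-dione to a resorcinol dimethyl ether: the HI formed catalyses conversion of both carbonyl groups into methyl enol ethers, iodine substitutes an α position, and loss of HI with tautomerization gives the arene. Only oxygens on carbonyl carbons can be methylated in this way, so the sp3-bound benzyl ether on the future C1 should stay as it is, and both transient stereocentres disappear.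

Step 6
Reactants: 10 2-(benzyloxy)-1-heneicosyl-3,5-dimethoxybenzene
Product: 11 6-n-heneicosyl-2,4-dimethoxyphenol
Conditions: H2 (1 atm), 10% Pd/C, EtOAc, rt
Reagents that add atoms: none
Why: Hydrogenolysis of an aryl benzyl ether over Pd/C; aryl methyl ethers, the arene and the saturated chain are inert, and the neutral, reducing medium suits the oxidation-prone p-methoxyphenol that is set free only here.

## Compound list

1 | 1-docosanol | CCCCCCCCCCCCCCCCCCCCCCO | starting material
2 | docosanal | CCCCCCCCCCCCCCCCCCCCCC=O | intermediate
3 | 1-(triphenylphosphoranylidene)propan-2-one | CC(=O)C=P(c1ccccc1)(c1ccccc1)c1ccccc1 | starting material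
4 | (E)-pentacos-3-en-2-one | CCCCCCCCCCCCCCCCCCCCC/C=C/C(C)=O | intermediate
5 | diethyl 2-(benzyloxy)malonate | CCOC(=O)C(OCc1ccccc1)C(=O)OCC | starting material
6 | diethyl 2-(benzyloxy)-2-(2-oxopentacosan-4-yl)malonate (racemic Michael adduct) | CCCCCCCCCCCCCCCCCCCCCC(CC(C)=O)C(OCc1ccccc1)(C(=O)OCC)C(=O)OCC | intermediate (not isolated)
7 | ethyl 1-(benzyloxy)-2-heneicosyl-4,6-dioxocyclohexane-1-carboxylate (racemic; a diastereomer mixture is expected, the isomer with chain and benzyloxy cis is drawn) | CCCCCCCCCCCCCCCCCCCCC[C@@H]1CC(=O)CC(=O)[C@@]1(OCc1ccccc1)C(=O)OCC | intermediate
8 | 1-(benzyloxy)-2-heneicosyl-4,6-dioxocyclohexane-1-carboxylic acid (racemic; same relative configuration drawn) | CCCCCCCCCCCCCCCCCCCCC[C@@H]1CC(=O)CC(=O)[C@@]1(OCc1ccccc1)C(=O)O | intermediate (not isolated)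
9 | trans-4-(benzyloxy)-5-heneicosylcyclohexane-1,3-dione (racemic; the cis epimer is equally serviceable) | CCCCCCCCCCCCCCCCCCCCC[C@@H]1CC(=O)CC(=O)[C@H]1OCc1ccccc1 | intermediate
10 | 2-(benzyloxy)-1-heneicosyl-3,5-dimethoxybenzene | CCCCCCCCCCCCCCCCCCCCCc1cc(OC)cc(OC)c1OCc1ccccc1 | intermediate
11 | 6-n-heneicosyl-2,4-dimethoxyphenol | CCCCCCCCCCCCCCCCCCCCCc1cc(OC)cc(OC)c1O | target

## Step count and least certain steps

Total step count: 6. Longest linear sequence: 6 steps (1 to 2 to 4 to 7 to 9 to 10 to 11); 3 and 5 are purchased.

**Step 3 (key step).** The conjugate addition of the hindered, fully substituted alkoxymalonate carbanion to a β-alkyl enone is reversible and may rest on the side of the starting materials. Ethoxide could meanwhile deconjugate or self-condense the enone, and the Claisen closure that must build a quaternary carbon may be too slow to trap the adduct. Fallback: the annulation is kept, but a carbon instead of an oxygen marks C1. Setting out from 4, the same Michael–Claisen reaction with unsubstituted dimethyl malonate (NaOMe, MeOH), the classical unhindered case, would give methyl 2-heneicosyl-4,6-dioxocyclohexane-1-carboxylate F1. Iodine in methanol, followed by MeI/K2CO3 on any salicylate hydroxyl left unmethylated, would aromatize it to methyl 2-heneicosyl-4,6-dimethoxybenzoate F2. LiAlH4 would reduce the ester to (2-heneicosyl-4,6-dimethoxyphenyl)methanol F3, and MnO2 would oxidize this to 2-heneicosyl-4,6-dimethoxybenzaldehyde F4. Baeyer–Villiger (Dakin-type) oxidation with mCPBA, in which the electron-rich aryl group migrates, would give 2-heneicosyl-4,6-dimethoxyphenyl formate F5. Hydrolysis of F5 (aqueous NaOH–THF under argon, then acid) comes back to the route at 11. The cost is two or three steps more than the main line.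

**Step 5.** Four processes threaten it. Aromatization may overtake enol ether formation at one carbonyl and leave a monomethyl ether. Oxidation at the benzyloxy-bearing carbon followed by mixed-ketal formation with methanol could exchange benzyloxy for methoxy. The HI formed could cleave the benzyl ether. Acid-promoted loss of benzyl alcohol across the benzyloxy- and chain-bearing carbons would aromatize the ring without any oxidant and forfeit the C1 oxygen. Fallback: oxidation and methylation are separated. Setting out from 9, bromination at the carbon between the carbonyls followed by thermal dehydrobromination (Br2, 1 equiv, DMF, 0 °C then 80 °C), in the absence of methanol, would give 4-(benzyloxy)-5-heneicosylbenzene-1,3-diol F6, the same diol as A2 of Alternative 1. Williamson methylation of both hydroxyls (MeI, K2CO3, acetone, reflux) then rejoins the route at 10. A monomethyl ether from the main step would be converged on 10 by the same methylation.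

**Step 4.** Saponification of the crowded ester on the quaternary carbon may be slow, and prolonged heating with hydroxide could then open the ring by retro-Claisen cleavage or reverse the Michael addition. Fallback: the ester is removed by attack at its alkyl carbon instead of its acyl carbon. Setting out from 4 and 5, the annulation would be run with NaOMe in methanol, where 5 is transesterified in the flask to dimethyl 2-(benzyloxy)malonate F7. This would give methyl 1-(benzyloxy)-2-heneicosyl-4,6-dioxocyclohexane-1-carboxylate F8. Krapcho dealkoxycarbonylation (LiCl, wet DMSO, 140 °C; acidic work-up), in which chloride attacks the unhindered methyl group, would deliver 9, where the route is rejoined.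

**Step 6.** Iodine-containing residues from step 5 may poison the palladium surface, the waxy substrate may react slowly, and the electron-rich phenol may oxidize in air during filtration. Fallback: Lewis-acid debenzylation instead of hydrogenolysis. Setting out from 10, BCl3 with pentamethylbenzene as benzyl-cation scavenger (CH2Cl2, −40 °C, short reaction time), a method that spares aryl methyl ethers, comes back to the route at 11 under an inert atmosphere. It makes no new compound.

## Further compounds

F1 | step 3 | methyl 2-heneicosyl-4,6-dioxocyclohexane-1-carboxylate (racemic) | CCCCCCCCCCCCCCCCCCCCCC1CC(=O)CC(=O)C1C(=O)OC
F2 | step 3 | methyl 2-heneicosyl-4,6-dimethoxybenzoate | CCCCCCCCCCCCCCCCCCCCCc1cc(OC)cc(OC)c1C(=O)OC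
F3 | step 3 | (2-heneicosyl-4,6-dimethoxyphenyl)methanol | CCCCCCCCCCCCCCCCCCCCCc1cc(OC)cc(OC)c1CO
F4 | step 3 | 2-heneicosyl-4,6-dimethoxybenzaldehyde | CCCCCCCCCCCCCCCCCCCCCc1cc(OC)cc(OC)c1C=O
F5 | step 3 | 2-heneicosyl-4,6-dimethoxyphenyl formate | CCCCCCCCCCCCCCCCCCCCCc1cc(OC)cc(OC)c1OC=O
F6 | step 5 | 4-(benzyloxy)-5-heneicosylbenzene-1,3-diol | CCCCCCCCCCCCCCCCCCCCCc1cc(O)cc(O)c1OCc1ccccc1
F7 | step 4 | dimethyl 2-(benzyloxy)malonate | COC(=O)C(OCc1ccccc1)C(=O)OC
F8 | step 4 | methyl 1-(benzyloxy)-2-heneicosyl-4,6-dioxocyclohexane-1-carboxylate (racemic; one diastereomer drawn) | CCCCCCCCCCCCCCCCCCCCC[C@@H]1CC(=O)CC(=O)[C@@]1(OCc1ccccc1)C(=O)OC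
F0 | step 6 | none | none
A1 | alternative 1 | 3-(benzyloxy)-2-heneicosyl-6-methyl-4H-pyran-4-one | CCCCCCCCCCCCCCCCCCCCCc1oc(C)cc(=O)c1OCc1ccccc1
A2 | alternative 1 | 4-(benzyloxy)-5-heneicosylbenzene-1,3-diol | CCCCCCCCCCCCCCCCCCCCCc1cc(O)cc(O)c1OCc1ccccc1
A3 | alternative 1 | 5-hydroxy-2-methyl-4H-pyran-4-one | Cc1cc(=O)c(O)co1
A4 | alternative 1 | heneicosanal | CCCCCCCCCCCCCCCCCCCCC=O
A5 | alternative 2 | 3-methoxy-4-(methoxymethoxy)-4-(tricos-1-en-2-yl)cyclobut-2-en-1-one (racemic) | C=C(CCCCCCCCCCCCCCCCCCCCC)C1(OCOC)C(OC)=CC1=O
A6 | alternative 2 | 3-heneicosyl-5-methoxy-4-(methoxymethoxy)phenol | CCCCCCCCCCCCCCCCCCCCCc1cc(O)cc(OC)c1OCOC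
A7 | alternative 2 | 3-methoxycyclobut-3-ene-1,2-dione | COC1=CC(=O)C1=O
A8 | alternative 2 | 2-bromotricos-1-ene | C=C(Br)CCCCCCCCCCCCCCCCCCCCC
A9 | alternative 3 | methyl 3,5,7-trioxooctacosanoate | CCCCCCCCCCCCCCCCCCCCCC(=O)CC(=O)CC(=O)CC(=O)OC
A10 | alternative 3 | methyl 2-heneicosyl-4,6-dihydroxybenzoate | CCCCCCCCCCCCCCCCCCCCCc1cc(O)cc(O)c1C(=O)OC
A11 | alternative 3 | methyl docosanoate | CCCCCCCCCCCCCCCCCCCCCC(=O)OC
A12 | alternative 3 | methyl 3,5-dioxohexanoate | CC(=O)CC(=O)CC(=O)OC
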